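Colleague, you want a quick number for the flask, and your hunch is the midpoint of the elm and alder readings at 12.0 h, 67.0%. I would count turnovers instead of averaging.

| setting | elm | alder | flask |
|---|---|---|---|
| starting complex | 0.067 M | 0.15 M | 0.10 M |
| incoming ligand | 2 equiv | 2 equiv | 2.00 equiv |
| remark | run made earlier | run made earlier |  |
| time |  |  | 12 h |

| run | time / h | complex with one exchanged / % | starting complex / % |
|---|---|---|---|
| elm | 2.50 | 18 | 78 |
| elm | 5.00 | 32 | 60 |
| elm | 8.00 | 46 | 46 |
| elm | 10.0 | 49 | 45 |
| elm | 12.0 | 57 | 37 |
| elm | 15.0 | 65 | 31 |
| alder | 1.00 | 16 | 77 |
| alder | 3.00 | 38 | 52 |
| alder | 5.00 | 52 | 39 |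
| alder | 8.00 | 65 | 28 |
| alder | 12.0 | 77 | 16 |
| alder | 15.0 | 81 | 10 |

(standard deviation of a reading: 1.5 percentage points)

- the analysis behind the earlier runs scatters by 1.5 percentage points, standard deviation
- a reading or a percentage of complex with one exchanged counts all its forms, free or not

* equivalents of incoming ligand to starting complex, everything else as given, that leave most complex with one exchanged at 12 h
* the amount of complex with one exchanged then, in percent of the starting complex charged
* the amount of complex with one exchanged with the amounts as given

Take f as the fraction left of the starting complex, the limiting reagent. I reckon the fraction of incoming ligand left by charging one ligand per complex lost. My turnover count, 0.827 in alder at 8.00 h, is the natural logarithm of that ligand fraction over f. For second-order steps at fixed equivalents, it grows with concentration times time. Carried to elm at 15.0 h, it gives 33.4% left, and the reading is 31%.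

The flask has the same concentration times time as alder at 8.00 h. So I say 28.0% starting complex left, and I read 65% complex with one exchanged from alder. I have no count of my own for the best charge.

The forecast, which finds that “the rates roughly fit second order”, says 68%, above my figure. For the best charge it says 81% at 3.8 equiv.

The flask gives 67.6%, and 79.3% at 4.02 equiv.

    starting complex + incoming ligand ⇌ leaving ligand + complex with one exchanged (K = 1.07, k = 0.788 /M/h)
    complex with one exchanged + incoming ligand ⇌ leaving ligand + complex with two exchanged (K = 0.290, k = 1.44 /M/h)
    complex with two exchanged + incoming ligand ⇌ leaving ligand + complex with three exchanged (K = 1.65, k = 0.867 /M/h)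
    leaving ligand → by-product carried off (k = 0.150 /h)
    crystals ⇌ complex with one exchanged, rate k5*(cs5 - [complex with one exchanged]) while solid is left; crystals form when [complex with one exchanged] > cs5 (solubility = 1.60 mM, k = 2.00 /h)
    starting complex + complex with one exchanged → side product (k = 0.119 /M/h)

My count of 0.827 left 28.0% starting complex, and the flask holds 25.8%. In the flask, complex with one exchanged stands this high mainly through the ceiling on its dissolved form: the run without that ceiling gives 33.4%, not 67.6%, and crystals hold 64.8%. In a neighbour flask charged with 0.25 M, the count rises to 2.07, which leaves 6.76%. That neighbour holds 6.80% starting complex and 85.2% complex with one exchanged.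

The runs are simulated for an exercise, and the scatter is random.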